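The earlier runs and the new flask were generated by integration with made-up constants; the scatter is artificial.

Decide first to count coupling partner and set the clock aside: what you need from each flask is what stands in it at the end.

| setting | north-west | south-east | eta | delta | gamma |
|---|---|---|---|---|---|
| substrate | 0.50 M | 0.50 M | 0.50 M | 0.50 M | 0.50 M |
| coupling partner | 0.44 M | 1.2 M | 0.500 M | 0.600 M | 2.00 M |
| capture agent | 10 mM | 10 mM | 10.0 mM | 10.0 mM | 10.0 mM |
| remark | run made earlier | run made earlier |  |  |  |
| time |  |  | 5.0 d | 5.0 d | 5.0 d |

- north-west (time / d: first product / %, tris adduct / %): 0.417: 34, 7; 0.625: 31, 8; 1.04: 31, 9; 1.67: 34, 8; 3.00: 29, 8; 5.00: 31, 11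
- south-east (time / d: first product / %, tris adduct / %): 0.417: 22, 25; 0.625: 25, 29; 1.04: 20, 25; 1.67: 21, 27; 3.00: 22, 23; 5.00: 20, 28

(readings scatter by 1.5 percentage points)

1. first product at the end, in percent of the substrate charged, for each flask in turn (eta, delta, gamma)



Both earlier runs are flat from the first sample at 0.417 d, so I treat each as finished and read it as a flask that stopped for want of coupling partner, the limiting reagent. Each run is then described by its loading, north-west 0.880 and south-east 2.40: this is the loading, the equivalents of coupling partner charged per substrate, c(coupling partner)/c(substrate). In the last readings of the south-east run, first product holds one partner and tris adduct three, which, with the partner taken as used up, leaves 2.62 partners for each substrate not seen in those two. That is more than a bis adduct could hold, so I assume a further rung above tris, making a ladder of 4 partners.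

Two extreme flasks can then be solved in the head. If each partner found fresh substrate, first product would equal the loading, 88.0% in north-west. If each reacting substrate climbed to the top, first product would be nil. The reading of 31% lies between them, so I expect first product to rise with loading, pass a top and fall to nil at the ceiling of 4 partners per substrate. Eta has a loading of 1.00 and delta 1.20, both close to north-west, so I commit to about 31% for each. Gamma has 4.00, which meets the ceiling, so I expect first product near nil.

The forecast, which says “I therefore interpolate empirically”, gives 30.5%, 29% and 16%, and so parts from my reckoning at gamma.

The flasks give 32.4%, 32.2% and 0.204%.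

    coupling partner + tris adduct → over-reaction product (k = 0.420 M⁻¹ h⁻¹)
    substrate + coupling partner → first product (k = 0.420 M⁻¹ h⁻¹)
    first product + capture agent → trapped intermediate (k = 2.80 M⁻¹ h⁻¹)
    coupling partner + first product → bis adduct (k = 0.500 M⁻¹ h⁻¹)
    coupling partner + bis adduct → tris adduct (k = 1.30 M⁻¹ h⁻¹)

In delta, at loading 1.20, coupling partner fell under 2% of its charge at 0.648 d, sooner than the 5.0 d of the run, and first product stood at 32.2% at 2.50 d and 32.2% at 5.00 d. In gamma, at loading 4.00, 2.1% of the coupling partner's charge still stood at 5.00 d, with over-reaction product at 96.1%.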